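**Retrosynthetic overview**

1. Benzofuran numbering is used: unit 1 (unprimed) carries the styryl group at C6, and unit 2 (primed) is bonded through C6′ to C3. The strategy rests on the benzene ring of unit 2 (C3a′, C4′, C5′, C6′, C7′, C7a′): it bears only oxygen at C4′ and unit 1 at C6′, and it is fused to a furan whose O1′–C2′–C3′ chain can tether two alkynes.
2. Target 31 ⇐ BBr3 demethylation and Tamao oxidation (C4′–Si to C4′–OH) ⇐ silylarene 28 ⇐ rhodium-catalysed (2+2+2) cycloaddition of 1,6-diyne 27 with terminal alkyne 13, forming C3a′–C7a′, C4′–C5′ and C6′–C7′.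
3. Alkyne 13 ⇐ Ohira–Bestmann and Heck reactions ⇐ trans ester 9 ⇐ enantioselective carbenoid C–H insertion of aryldiazoacetate 7, made from 3-bromo-5-methoxyphenol.
4. Diyne 27 ⇐ O-ethynylation of anti alcohol 23 ⇐ chiral allenylzinc addition to 4-methoxybenzaldehyde ⇐ (R)-propargylic mesylate 20 from 3,5-dimethoxybenzaldehyde.
5. Ring order: dihydrofuran ring of unit 1 (step 5; its benzene ring is bought), then the dihydrofuran and benzene rings of unit 2 together (step 15).

Key step: step 15

Assumption: (S,S)-ProPhenol (step 10) is taken to give the configuration drawn for 19; should the sense of induction be opposite, the mirror-image ligand is used with no other change. Rh2(PTTL)4 (step 5) is used as the enantiomer that gives the configuration drawn for 8.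

**Route**

Step 1
Reactants: 1 3-bromo-5-methoxyphenol; 2 4-methoxybenzyl chloride
Product: 3 1-bromo-3-methoxy-5-[(4-methoxybenzyl)oxy]benzene
Conditions: K2CO3, Bu4NI (cat.), DMF, 50 °C
Reagents that add atoms: none
Why: Williamson ether synthesis on the only phenol installs the benzylic CH2 that later becomes C2 of unit 1 together with its 4-methoxyphenyl group.

Step 2
Reactants: 3 1-bromo-3-methoxy-5-[(4-methoxybenzyl)oxy]benzene
Product: 5 methyl 2-{4-bromo-2-methoxy-6-[(4-methoxybenzyl)oxy]phenyl}-2-oxoacetate, via aryllithium 4 (not isolated)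
Conditions: LiN(iPr)2, THF, −78 °C; then inverse addition to (CO2Me)2 (3 equiv), THF, −78 °C
Reagents that add atoms: dimethyl oxalate, COC(=O)C(=O)OC
Why: Directed ortho-metalation at the carbon flanked by both alkoxy groups (the amide base does not exchange the bromide) followed by acylation with excess oxalate should give the aryl glyoxylate.

Step 3
Reactants: 5 methyl 2-{4-bromo-2-methoxy-6-[(4-methoxybenzyl)oxy]phenyl}-2-oxoacetate
Product: 6 methyl 2-{4-bromo-2-methoxy-6-[(4-methoxybenzyl)oxy]phenyl}-2-(tosylhydrazono)acetate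
Conditions: TsNHNH2, MeOH, 60 °C
Reagents that add atoms: 4-methylbenzenesulfonohydrazide, Cc1ccc(cc1)S(=O)(=O)NN
Why: Hydrazone condensation should occur at the ketone carbonyl, which is far more electrophilic than the ester.

Step 4
Reactants: 6 methyl 2-{4-bromo-2-methoxy-6-[(4-methoxybenzyl)oxy]phenyl}-2-(tosylhydrazono)acetate
Product: 7 methyl 2-{4-bromo-2-methoxy-6-[(4-methoxybenzyl)oxy]phenyl}-2-diazoacetate
Conditions: DBU, CH2Cl2, rt
Reagents that add atoms: none
Why: Bamford–Stevens elimination of sulfinate from the deprotonated tosylhydrazone should give the donor–acceptor aryldiazoacetate under mild conditions that leave the benzyl ether and the aryl bromide alone.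

Step 5
Reactants: 7 methyl 2-{4-bromo-2-methoxy-6-[(4-methoxybenzyl)oxy]phenyl}-2-diazoacetate
Product: 8 methyl (2S,3R)-6-bromo-4-methoxy-2-(4-methoxyphenyl)-2,3-dihydro-1-benzofuran-3-carboxylate (cis)
Conditions: Rh2(PTTL)4 (dirhodium tetrakis[N-phthaloyl-tert-leucinate], 1 mol%) of the handedness that delivers the (2S,3R)-ester, toluene, −60 °C
Reagents that add atoms: none
Why: Intramolecular 1,5 C–H insertion of the divalent rhodium carbenoid into the activated benzylic C–H of the 4-methoxybenzyl ether closes the dihydrofuran ring of unit 1, the chiral carboxylate ligands choosing one enantiotopic hydrogen so that C2 is set as S and the concerted insertion delivers the cis C3 ester.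

Step 6
Reactants: 8 methyl (2S,3R)-6-bromo-4-methoxy-2-(4-methoxyphenyl)-2,3-dihydro-1-benzofuran-3-carboxylate
Product: 9 methyl (2S,3S)-6-bromo-4-methoxy-2-(4-methoxyphenyl)-2,3-dihydro-1-benzofuran-3-carboxylate (trans)
Conditions: NaOMe (0.5 equiv), MeOH/THF, rt
Reagents that add atoms: none
Why: Thermodynamic epimerisation through the ester enolate moves C3 to the more stable trans arrangement while C2 is untouched, ring opening by β-elimination being stereoelectronically disfavoured in the five-membered ring.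

Step 7
Reactants: 9 methyl (2S,3S)-6-bromo-4-methoxy-2-(4-methoxyphenyl)-2,3-dihydro-1-benzofuran-3-carboxylate; 10 4-methoxystyrene
Product: 11 methyl (2S,3S)-4-methoxy-2-(4-methoxyphenyl)-6-[(E)-2-(4-methoxyphenyl)ethenyl]-2,3-dihydro-1-benzofuran-3-carboxylate
Conditions: Pd(OAc)2 (5 mol%), P(o-tol)3, Et3N, DMF, 100 °C
Reagents that add atoms: none
Why: Heck reaction of a 3,5-dioxygenated aryl bromide with a styrene is the standard stilbene synthesis, syn insertion and syn β-hydride elimination giving the E alkene, and the amine base can only hold C3 in its trans configuration.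

Step 8
Reactants: 11 methyl (2S,3S)-4-methoxy-2-(4-methoxyphenyl)-6-[(E)-2-(4-methoxyphenyl)ethenyl]-2,3-dihydro-1-benzofuran-3-carboxylate
Product: 13 (2S,3S)-3-ethynyl-4-methoxy-2-(4-methoxyphenyl)-6-[(E)-2-(4-methoxyphenyl)ethenyl]-2,3-dihydro-1-benzofuran, via aldehyde 12 (not isolated)
Conditions: iBu2AlH (1.1 equiv), CH2Cl2, −78 °C; then MeOH, K2CO3, dimethyl (1-diazo-2-oxopropyl)phosphonate, −78 °C to rt
Reagents that add atoms: dimethyl (1-diazo-2-oxopropyl)phosphonate, COP(=O)(OC)C(=[N+]=[N-])C(C)=O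
Why: One-pot half-reduction and Ohira–Bestmann homologation converts the ester into the terminal alkyne without isolating the epimerisable aldehyde, and the carbonate base can only return C3 to the favoured trans configuration.

Step 9
Reactants: 14 benzyl(chloro)dimethylsilane; 15 ethynylmagnesium bromide
Product: 16 benzyl(ethynyl)dimethylsilane
Conditions: THF, 0 °C to rt
Reagents that add atoms: none
Why: Nucleophilic substitution at silicon by the alkynyl Grignard reagent is a standard preparation of silylacetylenes.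

Step 10
Reactants: 17 3,5-dimethoxybenzaldehyde; 16 benzyl(ethynyl)dimethylsilane
Product: 19 (R)-3-[benzyl(dimethyl)silyl]-1-(3,5-dimethoxyphenyl)prop-2-yn-1-ol, via methylzinc acetylide 18 (not isolated)
Conditions: Me2Zn (3 equiv), (S,S)-ProPhenol (10 mol%), Ph3PO (20 mol%), toluene, 0 °C to rt
Reagents that add atoms: none
Why: Dinuclear zinc–ProPhenol catalysed enantioselective alkynylation of an aromatic aldehyde, in which the chiral dizinc pocket delivers the alkynyl group to one carbonyl face and so sets the carbinol centre as R.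

Step 11
Reactants: 19 (R)-3-[benzyl(dimethyl)silyl]-1-(3,5-dimethoxyphenyl)prop-2-yn-1-ol
Product: 20 (R)-3-[benzyl(dimethyl)silyl]-1-(3,5-dimethoxyphenyl)prop-2-yn-1-yl methanesulfonate
Conditions: MsCl, Et3N, CH2Cl2, −78 °C; used crude at once
Reagents that add atoms: methanesulfonyl chloride, CS(=O)(=O)Cl
Why: O-Sulfonylation leaves the stereocentre untouched, and the two meta methoxy groups do not stabilise a benzylic cation, so the mesylate should survive at low temperature without ionising.

Step 12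
Reactants: 20 (R)-3-[benzyl(dimethyl)silyl]-1-(3,5-dimethoxyphenyl)prop-2-yn-1-yl methanesulfonate; 21 4-methoxybenzaldehyde
Product: 23 (1S,2S)-4-[benzyl(dimethyl)silyl]-2-(3,5-dimethoxyphenyl)-1-(4-methoxyphenyl)but-3-yn-1-ol, via allenylzinc 22 (not isolated)
Conditions: Pd(OAc)2 (5 mol%), PPh3 (5 mol%), Et2Zn (3 equiv), THF, −78 to −20 °C
Reagents that add atoms: none
Why: Marshall propargylation, in which zerovalent palladium displaces the mesylate anti (SN2′), transmetalation to zinc occurs with retention and the (aS)-allenylzinc adds through a closed six-membered SE2′ transition state, so that C2 is set with net inversion of the mesylate centre and C1 by placing the aldehyde aryl group anti to the 3,5-dimethoxyphenyl group (anti adduct).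

Step 13
Reactants: 23 (1S,2S)-4-[benzyl(dimethyl)silyl]-2-(3,5-dimethoxyphenyl)-1-(4-methoxyphenyl)but-3-yn-1-ol
Product: 25 benzyl{(3S,4S)-4-[(E)-1,2-dichloroethenyloxy]-3-(3,5-dimethoxyphenyl)-4-(4-methoxyphenyl)but-1-yn-1-yl}dimethylsilane, via potassium alkoxide 24 (not isolated)
Conditions: KH (1.1 equiv), THF, 0 °C; Cl2C=CHCl (1.1 equiv), −40 °C to rt
Reagents that add atoms: trichloroethylene, ClC=C(Cl)Cl
Why: The trichloroethylene route to ynol ethers, in which the alkoxide adds anti to dichloroacetylene generated in the flask, should give the (E)-1,2-dichlorovinyl ether without touching either stereocentre, the alkoxide being kept cold and consumed as it forms.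

Step 14
Reactants: 25 benzyl{(3S,4S)-4-[(E)-1,2-dichloroethenyloxy]-3-(3,5-dimethoxyphenyl)-4-(4-methoxyphenyl)but-1-yn-1-yl}dimethylsilane
Product: 27 benzyl[(3S,4S)-3-(3,5-dimethoxyphenyl)-4-(ethynyloxy)-4-(4-methoxyphenyl)but-1-yn-1-yl]dimethylsilane, via lithium alkoxyacetylide 26 (not isolated)
Conditions: n-BuLi (2.05 equiv), THF, −78 °C; MeOH, −78 °C; kept cold and used at once
Reagents that add atoms: none
Why: Vinylic deprotonation, β-elimination of chloride and chlorine–lithium exchange give the alkoxyacetylide, which is protonated cold, the exact stoichiometry and low temperature being chosen so that the benzylic–propargylic C–H is not deprotonated.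

Step 15
Reactants: 27 benzyl[(3S,4S)-3-(3,5-dimethoxyphenyl)-4-(ethynyloxy)-4-(4-methoxyphenyl)but-1-yn-1-yl]dimethylsilane; 13 (2S,3S)-3-ethynyl-4-methoxy-2-(4-methoxyphenyl)-6-[(E)-2-(4-methoxyphenyl)ethenyl]-2,3-dihydro-1-benzofuran
Product: 28 benzyl{(2S,3S)-3-(3,5-dimethoxyphenyl)-2-(4-methoxyphenyl)-6-[(2S,3S)-4-methoxy-2-(4-methoxyphenyl)-6-[(E)-2-(4-methoxyphenyl)ethenyl]-2,3-dihydro-1-benzofuran-3-yl]-2,3-dihydro-1-benzofuran-4-yl}dimethylsilane
Conditions: [Rh(cod)2]BF4 (10 mol%), rac-BINAP (10 mol%), CH2Cl2, H2 (1 atm) 30 min then argon; 13 (1.0 equiv), then 27 (1.3 equiv) by syringe pump, rt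
Reagents that add atoms: none
Why: Proposed new method: the cationic monovalent rhodium–BINAP fragment should couple the two tethered alkynes of 27 oxidatively to a rhodacyclopentadiene (forming C3a′–C7a′), insert the terminal alkyne of 13 and reductively eliminate (forming C4′–C5′ and C6′–C7′), the closest known reaction type being the rhodium-catalysed (2+2+2) cycloaddition of unsymmetrical 1,6-diynes with terminal alkynes, together with the known cycloadditions of alkynyl ethers and of silylalkynes. The dihydrofuran ring closes in the oxidative cyclisation across the three-atom O1′–C2′–C3′ tether, the usual five-membered-ring mode of 1,6-diynes, and the benzene ring closes by the final C–C reductive elimination from the seven-membered rhodacycle. No stereocentre is formed: C2, C3, C2′ and C3′ are sp3 carbons carried in from 13 and 27 and are not touched by the metal, and the anti arrangement of the two aryl groups on the tether lets it fold without strain. The step needs regioselectivity, unit 1 at C6′ and not at C5′, which the bulky benzyldimethylsilyl group at the C4′ end of the rhodacycle should secure by forcing the substituted alkyne carbon to bond to the unhindered C7′ end. It also needs cross- over homo-cycloaddition, which slow addition of 27 at room temperature should favour, the mild temperature also keeping the benzylic alkynyl ether from sigmatropic rearrangement.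

Step 16
Reactants: 28 the C4′-benzyldimethylsilyl hexamethyl ether from step 15
Product: 30 (2S,3S)-3-(3,5-dimethoxyphenyl)-2-(4-methoxyphenyl)-6-[(2S,3S)-4-methoxy-2-(4-methoxyphenyl)-6-[(E)-2-(4-methoxyphenyl)ethenyl]-2,3-dihydro-1-benzofuran-3-yl]-2,3-dihydro-1-benzofuran-4-ol, via silanol 29 (not isolated)
Conditions: Bu4NF (2 equiv), THF, 0 °C to rt; then KHCO3, 30% aq H2O2, MeOH, 40 °C
Reagents that add atoms: hydrogen peroxide, OO
Why: Tamao–Fleming oxidation, in which fluoride removes the benzyl group from silicon to give the aryl silanol and the peroxide adduct then undergoes 1,2-aryl migration from silicon to oxygen, placing the hydroxyl exactly at C4′ while the stilbene and the benzylic ethers are inert to buffered peroxide.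

Step 17
Reactants: 30 the C4′-phenol hexamethyl ether from step 16
Product: 31 target, (2S,3S)-3-(3,5-dihydroxyphenyl)-6-[(2S,3S)-4-hydroxy-2-(4-hydroxyphenyl)-6-[(E)-2-(4-hydroxyphenyl)ethenyl]-2,3-dihydro-1-benzofuran-3-yl]-2-(4-hydroxyphenyl)-2,3-dihydro-1-benzofuran-4-ol
Conditions: BBr3 (15 equiv), CH2Cl2, −78 °C to rt; aqueous work-up
Reagents that add atoms: none
Why: Lewis-acid demethylation by bromide attack on the O-methyl groups of the boron-complexed aryl ethers is the customary final step for permethylated stilbene oligomers, the low temperature limiting ionisation of the 2-aryl benzylic C–O bonds so that all four stereocentres should be kept.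

**Compound list**

1 | 3-bromo-5-methoxyphenol | COc1cc(O)cc(Br)c1 | starting material
2 | 4-methoxybenzyl chloride | COc1ccc(CCl)cc1 | starting material
3 | 1-bromo-3-methoxy-5-[(4-methoxybenzyl)oxy]benzene | COc1cc(Br)cc(OCc2ccc(OC)cc2)c1 | intermediate
4 | {4-bromo-2-methoxy-6-[(4-methoxybenzyl)oxy]phenyl}lithium (not isolated) | [Li]c1c(OC)cc(Br)cc1OCc1ccc(OC)cc1 | intermediate
5 | methyl 2-{4-bromo-2-methoxy-6-[(4-methoxybenzyl)oxy]phenyl}-2-oxoacetate | COC(=O)C(=O)c1c(OC)cc(Br)cc1OCc1ccc(OC)cc1 | intermediate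
6 | tosylhydrazone of 5 (C=N geometry not defined) | COC(=O)C(=NNS(=O)(=O)c1ccc(C)cc1)c1c(OC)cc(Br)cc1OCc1ccc(OC)cc1 | intermediate
7 | methyl 2-{4-bromo-2-methoxy-6-[(4-methoxybenzyl)oxy]phenyl}-2-diazoacetate | COC(=O)C(=[N+]=[N-])c1c(OC)cc(Br)cc1OCc1ccc(OC)cc1 | intermediate
8 | methyl (2S,3R)-6-bromo-4-methoxy-2-(4-methoxyphenyl)-2,3-dihydro-1-benzofuran-3-carboxylate (cis) | Brc1cc(OC)c2c(c1)O[C@H](c1ccc(OC)cc1)[C@@H]2C(=O)OC | intermediate
9 | methyl (2S,3S)-6-bromo-4-methoxy-2-(4-methoxyphenyl)-2,3-dihydro-1-benzofuran-3-carboxylate (trans) | Brc1cc(OC)c2c(c1)O[C@H](c1ccc(OC)cc1)[C@H]2C(=O)OC | intermediate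
10 | 4-methoxystyrene | C=Cc1ccc(OC)cc1 | starting material
11 | methyl (2S,3S)-4-methoxy-2-(4-methoxyphenyl)-6-[(E)-2-(4-methoxyphenyl)ethenyl]-2,3-dihydro-1-benzofuran-3-carboxylate | COc1ccc(/C=C/c2cc(OC)c3c(c2)O[C@H](c2ccc(OC)cc2)[C@H]3C(=O)OC)cc1 | intermediate
12 | (2S,3S)-4-methoxy-2-(4-methoxyphenyl)-6-[(E)-2-(4-methoxyphenyl)ethenyl]-2,3-dihydro-1-benzofuran-3-carbaldehyde (not isolated) | COc1ccc(/C=C/c2cc(OC)c3c(c2)O[C@H](c2ccc(OC)cc2)[C@H]3C=O)cc1 | intermediate
13 | (2S,3S)-3-ethynyl-4-methoxy-2-(4-methoxyphenyl)-6-[(E)-2-(4-methoxyphenyl)ethenyl]-2,3-dihydro-1-benzofuran | COc1ccc(/C=C/c2cc(OC)c3c(c2)O[C@H](c2ccc(OC)cc2)[C@H]3C#C)cc1 | intermediate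
14 | benzyl(chloro)dimethylsilane | C[Si](C)(Cl)Cc1ccccc1 | starting material
15 | ethynylmagnesium bromide | C#C[Mg]Br | starting material
16 | benzyl(ethynyl)dimethylsilane | C#C[Si](C)(C)Cc1ccccc1 | intermediate
17 | 3,5-dimethoxybenzaldehyde | COc1cc(C=O)cc(OC)c1 | starting material
18 | methyl{[benzyl(dimethyl)silyl]ethynyl}zinc (not isolated) | C[Zn]C#C[Si](C)(C)Cc1ccccc1 | intermediate
19 | (R)-3-[benzyl(dimethyl)silyl]-1-(3,5-dimethoxyphenyl)prop-2-yn-1-ol | O[C@@H](C#C[Si](C)(C)Cc1ccccc1)c1cc(OC)cc(OC)c1 | intermediate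
20 | (R)-3-[benzyl(dimethyl)silyl]-1-(3,5-dimethoxyphenyl)prop-2-yn-1-yl methanesulfonate | CS(=O)(=O)O[C@@H](C#C[Si](C)(C)Cc1ccccc1)c1cc(OC)cc(OC)c1 | intermediate
21 | 4-methoxybenzaldehyde | COc1ccc(C=O)cc1 | starting material
22 | (aS)-{1-[benzyl(dimethyl)silyl]-3-(3,5-dimethoxyphenyl)propa-1,2-dien-1-yl}(ethyl)zinc (not isolated) | CC[Zn]C([Si](C)(C)Cc1ccccc1)=[C@@]=C([H])c1cc(OC)cc(OC)c1 | intermediate
23 | (1S,2S)-4-[benzyl(dimethyl)silyl]-2-(3,5-dimethoxyphenyl)-1-(4-methoxyphenyl)but-3-yn-1-ol | O[C@H](c1ccc(OC)cc1)[C@H](C#C[Si](C)(C)Cc1ccccc1)c1cc(OC)cc(OC)c1 | intermediate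
24 | potassium alkoxide of 23 (not isolated) | [K+].[O-][C@H](c1ccc(OC)cc1)[C@H](C#C[Si](C)(C)Cc1ccccc1)c1cc(OC)cc(OC)c1 | intermediate
25 | benzyl{(3S,4S)-4-[(E)-1,2-dichloroethenyloxy]-3-(3,5-dimethoxyphenyl)-4-(4-methoxyphenyl)but-1-yn-1-yl}dimethylsilane | Cl/C=C(/Cl)O[C@H](c1ccc(OC)cc1)[C@H](C#C[Si](C)(C)Cc1ccccc1)c1cc(OC)cc(OC)c1 | intermediate
26 | lithium alkoxyacetylide of 27 (not isolated) | [Li]C#CO[C@H](c1ccc(OC)cc1)[C@H](C#C[Si](C)(C)Cc1ccccc1)c1cc(OC)cc(OC)c1 | intermediate
27 | benzyl[(3S,4S)-3-(3,5-dimethoxyphenyl)-4-(ethynyloxy)-4-(4-methoxyphenyl)but-1-yn-1-yl]dimethylsilane | C#CO[C@H](c1ccc(OC)cc1)[C@H](C#C[Si](C)(C)Cc1ccccc1)c1cc(OC)cc(OC)c1 | intermediate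
28 | (2S,3S,2′S,3′S) target skeleton with benzyldimethylsilyl at C4′ and six methyl ethers | COc1ccc(/C=C/c2cc(OC)c3c(c2)O[C@H](c2ccc(OC)cc2)[C@H]3c2cc([Si](C)(C)Cc4ccccc4)c3c(c2)O[C@H](c2ccc(OC)cc2)[C@H]3c2cc(OC)cc(OC)c2)cc1 | intermediate
29 | (2S,3S,2′S,3′S) C4′-hydroxydimethylsilyl hexamethyl ether (not isolated) | COc1ccc(/C=C/c2cc(OC)c3c(c2)O[C@H](c2ccc(OC)cc2)[C@H]3c2cc([Si](C)(C)O)c3c(c2)O[C@H](c2ccc(OC)cc2)[C@H]3c2cc(OC)cc(OC)c2)cc1 | intermediate
30 | (2S,3S,2′S,3′S) C4′-phenol hexamethyl ether | COc1ccc(/C=C/c2cc(OC)c3c(c2)O[C@H](c2ccc(OC)cc2)[C@H]3c2cc(O)c3c(c2)O[C@H](c2ccc(OC)cc2)[C@H]3c2cc(OC)cc(OC)c2)cc1 | intermediate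
31 | CNP0248228.2, (2S,3S,2′S,3′S) heptaphenol | Oc1ccc(/C=C/c2cc(O)c3c(c2)O[C@H](c2ccc(O)cc2)[C@H]3c2cc(O)c3c(c2)O[C@H](c2ccc(O)cc2)[C@H]3c2cc(O)cc(O)c2)cc1 | target

**Step count**

Total: 17 steps. Longest linear sequence: 11 steps (steps 1–8, then 15–17).

**Steps most likely to fail**

1. Step 15 (Proposed new method). The electron-rich alkynyl ether may be consumed by homo-cycloaddition, oligomerisation or rearrangement at the cationic metal before the hindered silylalkyne enters the metallacycle, or the terminal alkyne may insert with the wrong orientation. The fallback uses known chemistry and gives up the arene construction: the C3–C6′ bond and the C3′–aryl bond are made by nickel-catalysed decarboxylative arylation of redox-active esters. It sets out from 9 and 11 and comes back at 31. Ester 9 would be saponified (LiOH, THF/H2O) to (2S,3S)-6-bromo-4-methoxy-2-(4-methoxyphenyl)-2,3-dihydro-1-benzofuran-3-carboxylic acid F1 and converted (N-hydroxyphthalimide, diisopropylcarbodiimide, DMAP) into its N-hydroxyphthalimide ester F2. Reductive cross-electrophile coupling of F2 with 1-iodo-3,5-dimethoxybenzene (NiBr2(dme), 4,4′-di-tert-butyl-2,2′-bipyridine, Zn, DMA, rt) should give (2S,3S)-6-bromo-3-(3,5-dimethoxyphenyl)-4-methoxy-2-(4-methoxyphenyl)-2,3-dihydro-1-benzofuran F3. The aryl iodide should react in preference to the aryl bromide, and the aryl group should enter the planar benzylic radical anti to the C2 aryl group, giving the trans isomer. Bromine–lithium exchange on F3 (n-BuLi, THF, −78 °C) and ZnCl2 would give the arylzinc chloride F4, used in solution. Ester 11 would be saponified to (2S,3S)-4-methoxy-2-(4-methoxyphenyl)-6-[(E)-2-(4-methoxyphenyl)ethenyl]-2,3-dihydro-1-benzofuran-3-carboxylic acid F5 and converted into its N-hydroxyphthalimide ester F6. Decarboxylative Negishi arylation of F6 with F4 (NiCl2·glyme, 4,4′-di-tert-butyl-2,2′-bipyridine, THF/DMF, rt) should give the (2S,3S,2′S,3′S) heptamethyl ether of the target F7, again trans by substrate control. BBr3 as in step 17 would then give 31.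

2. Step 12. Configurational integrity may be lost if the benzylic mesylate ionises or if the aryl-substituted allenylpalladium or allenylzinc racemises faster than it adds, which would erode both enantiomeric purity and anti selectivity. The fallback replaces the transient zinc reagent by an isolable, configurationally stable allenylboronate; it sets out from 19 and comes back at 23. Alcohol 19 would be converted (ClCO2Me, pyridine) into (R)-3-[benzyl(dimethyl)silyl]-1-(3,5-dimethoxyphenyl)prop-2-yn-1-yl methyl carbonate F8. Monovalent-copper-catalysed γ-selective anti SN2′ borylation (CuOtBu, Xantphos, B2pin2, THF) should give (aR)-2-{1-[benzyl(dimethyl)silyl]-3-(3,5-dimethoxyphenyl)propa-1,2-dien-1-yl}-4,4,5,5-tetramethyl-1,3,2-dioxaborolane F9. Heated with 21 in toluene, F9 should add through the same closed six-membered SE2′ transition state and give 23.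

3. Step 13. The potassium alkoxide 24 may abstract the benzylic–propargylic hydrogen (propargyl-to-allenyl isomerisation, epimerisation at the aryl-bearing carbon), attack the alkynylsilane, or fragment by retro-propargylation before it is trapped. The fallback avoids any alkoxide; it sets out from 23 and comes back at 27. Alcohol 23 would be formylated (acetic formic anhydride, pyridine) to (1S,2S)-4-[benzyl(dimethyl)silyl]-2-(3,5-dimethoxyphenyl)-1-(4-methoxyphenyl)but-3-yn-1-yl formate F10. Wittig-type dichloromethylenation (PPh3, CCl4, THF, 60 °C) should give benzyl{(3S,4S)-4-(2,2-dichloroethenyloxy)-3-(3,5-dimethoxyphenyl)-4-(4-methoxyphenyl)but-1-yn-1-yl}dimethylsilane F11. n-BuLi (2.05 equiv, THF, −78 °C) and a cold methanol quench, as in step 14, would then give 27.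

**Further compounds**

F1 | step 15 | (2S,3S)-6-bromo-4-methoxy-2-(4-methoxyphenyl)-2,3-dihydro-1-benzofuran-3-carboxylic acid | Brc1cc(OC)c2c(c1)O[C@H](c1ccc(OC)cc1)[C@H]2C(=O)O
F2 | step 15 | N-hydroxyphthalimide ester of F1 | Brc1cc(OC)c2c(c1)O[C@H](c1ccc(OC)cc1)[C@H]2C(=O)ON1C(=O)c2ccccc2C1=O
F3 | step 15 | (2S,3S)-6-bromo-3-(3,5-dimethoxyphenyl)-4-methoxy-2-(4-methoxyphenyl)-2,3-dihydro-1-benzofuran | Brc1cc(OC)c2c(c1)O[C@H](c1ccc(OC)cc1)[C@H]2c1cc(OC)cc(OC)c1
F4 | step 15 | [(2S,3S)-3-(3,5-dimethoxyphenyl)-4-methoxy-2-(4-methoxyphenyl)-2,3-dihydro-1-benzofuran-6-yl]zinc chloride | Cl[Zn]c1cc(OC)c2c(c1)O[C@H](c1ccc(OC)cc1)[C@H]2c1cc(OC)cc(OC)c1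
F5 | step 15 | (2S,3S)-4-methoxy-2-(4-methoxyphenyl)-6-[(E)-2-(4-methoxyphenyl)ethenyl]-2,3-dihydro-1-benzofuran-3-carboxylic acid | COc1ccc(/C=C/c2cc(OC)c3c(c2)O[C@H](c2ccc(OC)cc2)[C@H]3C(=O)O)cc1
F6 | step 15 | N-hydroxyphthalimide ester of F5 | COc1ccc(/C=C/c2cc(OC)c3c(c2)O[C@H](c2ccc(OC)cc2)[C@H]3C(=O)ON2C(=O)c3ccccc3C2=O)cc1
F7 | step 15 | (2S,3S,2′S,3′S) heptamethyl ether of the target | COc1ccc(/C=C/c2cc(OC)c3c(c2)O[C@H](c2ccc(OC)cc2)[C@H]3c2cc(OC)c3c(c2)O[C@H](c2ccc(OC)cc2)[C@H]3c2cc(OC)cc(OC)c2)cc1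
F8 | step 12 | (R)-3-[benzyl(dimethyl)silyl]-1-(3,5-dimethoxyphenyl)prop-2-yn-1-yl methyl carbonate | COC(=O)O[C@@H](C#C[Si](C)(C)Cc1ccccc1)c1cc(OC)cc(OC)c1
F9 | step 12 | (aR)-2-{1-[benzyl(dimethyl)silyl]-3-(3,5-dimethoxyphenyl)propa-1,2-dien-1-yl}-4,4,5,5-tetramethyl-1,3,2-dioxaborolane | CC1(C)OB(OC1(C)C)C([Si](C)(C)Cc1ccccc1)=[C@@]=C([H])c1cc(OC)cc(OC)c1
F10 | step 13 | (1S,2S)-4-[benzyl(dimethyl)silyl]-2-(3,5-dimethoxyphenyl)-1-(4-methoxyphenyl)but-3-yn-1-yl formate | O=CO[C@H](c1ccc(OC)cc1)[C@H](C#C[Si](C)(C)Cc1ccccc1)c1cc(OC)cc(OC)c1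
F11 | step 13 | benzyl{(3S,4S)-4-(2,2-dichloroethenyloxy)-3-(3,5-dimethoxyphenyl)-4-(4-methoxyphenyl)but-1-yn-1-yl}dimethylsilane | ClC(Cl)=CO[C@H](c1ccc(OC)cc1)[C@H](C#C[Si](C)(C)Cc1ccccc1)c1cc(OC)cc(OC)c1
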